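**Retrosynthetic overview**

1. Locants follow germacrane numbering (carbocycle C1–C10; lactone oxygen on C6, ring fusion C7, α-carbon C11, carbonyl C12, exocyclic methylene C13). The last C–C bond is C3–C4, closed as the ten-membered ring by a Nozaki–Hiyama–Kishi reaction of a (Z)-alkenyl iodide with a C3 aldehyde; the C9 angelate comes from a C9 ketone.
2. Key disconnection C7–C11: the lactone is closed by a phosphine-catalysed intramolecular Rauhut–Currier cycloisomerisation of an acyclic C6 acrylate onto an (E)-C7=C8–C9(=O) enone. This one step gives the ring, the exocyclic methylene, the C7 stereocenter and the C8 methylene.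
3. Enabling feature: the lactone oxygen on C6 and the ester oxygen on C9 are 1,4-related across C7–C8. With C9 as a ketone, C7 is the β-carbon of a γ-acyloxy enone, five atoms (C11–C12–O–C6–C7) from the acrylate α-carbon, and C13 is already the acrylate terminus.
4. The enone comes from cross-metathesis of a vinyl ketone (C1–C3, C9, C10; from the glutamic-acid-derived (S)-trityloxymethyl butyrolactone, C10 set by trans-selective methylation) with (3S,4Z)-5-iodohexa-1,4-dien-3-ol (C4–C7, C15; kinetic resolution, then trans-hydroalumination/iodination).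
5. Ring order: γ-lactone first (step 10), ten-membered carbocycle second (step 15).

Key step: step 10

**Route**

Step 1
Reactants: 1 (S)-5-[(trityloxy)methyl]dihydrofuran-2(3H)-one
Product: 3 (3R,5S)-3-methyl-5-[(trityloxy)methyl]dihydrofuran-2(3H)-one, via lithium enolate 2 (not isolated)
Conditions: LiN(iPr)2, THF, −78 °C; then MeI, −78 → −40 °C
Reagents that add atoms: iodomethane CI
Why: Enolate alkylation of a γ-substituted butyrolactone, in which methyl iodide approaches the planar enolate anti to the bulky trityloxymethyl group, so the trans (3R,5S) lactone carrying C10 (R) and C2 (S) of the target should predominate.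

Step 2
Reactants: 3 trans-methyl lactone
Product: 4 (2R,4S)-4-hydroxy-N-methoxy-N,2-dimethyl-5-(trityloxy)pentanamide
Conditions: MeNH(OMe)·HCl, i-PrMgCl, THF, −20 → 0 °C
Reagents that add atoms: N,O-dimethylhydroxylamine hydrochloride CNOC.Cl
Why: Weinreb aminolysis of the lactone by the chloromagnesium amide formed in the flask, which attacks the acyl carbon only and leaves the α-stereocenter untouched while freeing the C2 hydroxyl.

Step 3
Reactants: 4 hydroxy Weinreb amide
Product: 5 (2R,4S)-4-(tert-butyldimethylsilyloxy)-N-methoxy-N,2-dimethyl-5-(trityloxy)pentanamide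
Conditions: TBSCl, imidazole, DMF, 23 °C
Reagents that add atoms: tert-butyldimethylsilyl chloride CC(C)(C)[Si](C)(C)Cl
Why: Standard silylation of the secondary alcohol, which stops relactonisation and installs the α-silyloxy group later used for Felkin–Anh control at C3.

Step 4
Reactants: 5 silylated Weinreb amide
Product: 6 (4R,6S)-6-(tert-butyldimethylsilyloxy)-4-methyl-7-(trityloxy)hept-1-en-3-one
Conditions: CH2=CHMgBr, THF, −78 → 0 °C
Reagents that add atoms: vinylmagnesium bromide C=C[Mg]Br
Why: Weinreb ketone synthesis, in which the stable magnesium chelate of the tetrahedral adduct prevents over-addition and collapses to the vinyl ketone only on work-up.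

Step 5
Reactants: 7 acrolein; 8 prop-1-yn-1-ylmagnesium bromide
Product: 9 rac-hex-1-en-4-yn-3-ol
Conditions: THF, −78 °C
Reagents that add atoms: none
Why: 1,2-Addition of a hard alkynyl Grignard reagent to the aldehyde of acrolein at low temperature gives the racemic vinyl propynyl carbinol.

Step 6
Reactants: 9 rac-hex-1-en-4-yn-3-ol
Product: 10 (S)-hex-1-en-4-yn-3-ol
Conditions: Ti(OiPr)4 (0.15 equiv), L-(+)-diisopropyl tartrate (0.2 equiv), t-BuOOH (0.6 equiv), 4 Å sieves, CH2Cl2, −20 °C
Reagents that add atoms: none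
Why: Sharpless kinetic resolution, in which the L-(+)-tartrate catalyst epoxidises the vinyl group of the (R)-alcohol much faster (to the erythro epoxy alcohol) and should leave the (S)-alcohol, whose carbinol carbon becomes C6.

Step 7
Reactants: 10 (S)-hex-1-en-4-yn-3-ol
Product: 12 (3S,4Z)-5-iodohexa-1,4-dien-3-ol, via cyclic alkenylalanate 11 (not isolated)
Conditions: NaAlH2(OCH2CH2OMe)2, THF, 0 → 23 °C; then I2, −78 °C
Reagents that add atoms: iodine II
Why: Hydroxyl-directed trans-hydroalumination of the propargylic alcohol places aluminium on the distal alkyne carbon, and iodinolysis with retention gives the (Z)-alkenyl iodide with the carbinol carbon cis to iodine, the stereocenter being untouched.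

Step 8
Reactants: 6 vinyl ketone; 12 iodo dienol (2 equiv)
Product: 13 (2S,4R,6E,8S,9Z)-2-(tert-butyldimethylsilyloxy)-8-hydroxy-10-iodo-4-methyl-1-(trityloxy)undeca-6,9-dien-5-one
Conditions: second-generation Hoveyda–Grubbs catalyst (5 mol %), CH2Cl2, 40 °C
Reagents that add atoms: none
Why: Olefin cross-metathesis between an electron-poor vinyl ketone and a secondary allylic alcohol, which under thermodynamic control gives the (E)-enone, while the trisubstituted iodoalkene is inert to the ruthenium carbene.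

Step 9
Reactants: 13 γ-hydroxy enone
Product: 14 (2Z,4S,5E,8R,10S)-10-(tert-butyldimethylsilyloxy)-2-iodo-8-methyl-7-oxo-11-(trityloxy)undeca-2,5-dien-4-yl prop-2-enoate
Conditions: acryloyl chloride, i-Pr2NEt, CH2Cl2, −40 → 0 °C
Reagents that add atoms: acryloyl chloride C=CC(=O)Cl
Why: Standard O-acylation of the secondary bis-allylic alcohol with a hindered amine base at low temperature, mild enough to leave the γ-acyloxy enone intact.

Step 10
Reactants: 14 acrylate enone
Product: 15 (4S,5S)-4-[(3R,5S)-5-(tert-butyldimethylsilyloxy)-3-methyl-2-oxo-6-(trityloxy)hexyl]-5-[(Z)-2-iodoprop-1-en-1-yl]-3-methylidenedihydrofuran-2(3H)-one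
Conditions: PBu3 (20 mol %), t-AmOH/THF 1:1 (0.02 M, degassed), 23 °C
Reagents that add atoms: none
Why: Reversible conjugate addition of PBu3 to the unsubstituted acrylate terminus (C13) gives a β-phosphonio ester enolate that is nucleophilic at C11 and adds in Michael fashion to C7, the β-carbon of the (E)-enone; proton transfer from C11 to the ketone enolate and β-elimination of the phosphine then restore the C11=C13 double bond, so lactone, exocyclic methylene and C8 methylene arise in one catalytic isomerisation. The closest known reaction type is the intramolecular Rauhut–Currier reaction of O-acryloyl γ-oxygenated enones (4-acryloyloxy-cyclohexadienones), which gives α-methylene-γ-butyrolactones. The γ-lactone is closed in the 5-exo-trig mode (C11–C12–O–C6–C7). The new stereocenter C7 is controlled by C6: in the chair-like transition state H6 eclipses the C7=C8 bond (allylic 1,3-strain) and the iodoalkenyl group is pseudo-equatorial, so C5 and C8 should end up trans on the lactone, as in the target. The step needs phosphine addition to the acrylate and not the enone, and bond formation at C7 and not at the C9 carbonyl; the unhindered acrylate terminus, the β-substituent of the enone and the five-membered ring size secure this, and the alkenyl iodide and both ethers are inert to the phosphine.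

Step 11
Reactants: 15 keto lactone
Product: 16 (4S,5S)-4-[(2S,3R,5S)-5-(tert-butyldimethylsilyloxy)-2-hydroxy-3-methyl-6-(trityloxy)hexyl]-5-[(Z)-2-iodoprop-1-en-1-yl]-3-methylidenedihydrofuran-2(3H)-one
Conditions: (R)-2-methyl-CBS-oxazaborolidine (0.5 equiv), catecholborane (2 equiv), toluene, −78 → −40 °C
Reagents that add atoms: none
Why: Corey–Bakshi–Shibata reduction, in which the (R)-catalyst with the α-branched C10 residue as the large group delivers hydride to the face that also matches the Felkin–Anh preference of the (10R) α-methyl ketone, so the (9S) carbinol should form, while catecholborane leaves the α-methylene lactone alone.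

Step 12
Reactants: 16 C9 alcohol; 17 angelic acid
Product: 19 (2S,3R,5S)-5-(tert-butyldimethylsilyloxy)-1-[(2S,3S)-2-[(Z)-2-iodoprop-1-en-1-yl]-4-methylidene-5-oxotetrahydrofuran-3-yl]-3-methyl-6-(trityloxy)hexan-2-yl (Z)-2-methylbut-2-enoate, via angeloyl 2,4,6-trichlorobenzoyl anhydride 18 (not isolated)
Conditions: 17, 2,4,6-Cl3C6H2COCl, Et3N, toluene, 23 °C; then 16, DMAP (0.2 equiv), toluene, 60 °C
Reagents that add atoms: none
Why: Yamaguchi esterification through the preformed mixed anhydride, the established way to acylate hindered secondary alcohols with angelic acid with little Z-to-E isomerisation, with retention at C9.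

Step 13
Reactants: 19 trityl ether
Product: 20 (2S,3R,5S)-5-(tert-butyldimethylsilyloxy)-6-hydroxy-1-[(2S,3S)-2-[(Z)-2-iodoprop-1-en-1-yl]-4-methylidene-5-oxotetrahydrofuran-3-yl]-3-methylhexan-2-yl (Z)-2-methylbut-2-enoate
Conditions: CSA (0.2 equiv), MeOH/CH2Cl2 1:2, 0 °C
Reagents that add atoms: none
Why: Acid-catalysed methanolysis of the trityl ether through the trityl cation, which is much faster than cleavage of the secondary silyl ether and does not affect either ester.

Step 14
Reactants: 20 primary alcohol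
Product: 21 (2S,3R,5S)-5-(tert-butyldimethylsilyloxy)-1-[(2S,3S)-2-[(Z)-2-iodoprop-1-en-1-yl]-4-methylidene-5-oxotetrahydrofuran-3-yl]-3-methyl-6-oxohexan-2-yl (Z)-2-methylbut-2-enoate
Conditions: Dess–Martin periodinane, CH2Cl2, 0 → 23 °C
Reagents that add atoms: none
Why: Dess–Martin oxidation of the primary alcohol under near-neutral conditions, which should not epimerise the α-silyloxy aldehyde.

Step 15
Reactants: 21 iodo aldehyde
Product: 22 (3aS,5S,6R,8S,9R,10Z,11aR)-8-(tert-butyldimethylsilyloxy)-9-hydroxy-6,10-dimethyl-3-methylidene-2-oxo-2,3,3a,4,5,6,7,8,9,11a-decahydrocyclodeca[b]furan-5-yl (Z)-2-methylbut-2-enoate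
Conditions: CrCl2 (10 equiv), NiCl2 (0.1 equiv), DMSO/THF 3:1 (0.002 M, slow addition), 23 °C
Reagents that add atoms: none
Why: Nozaki–Hiyama–Kishi reaction, in which oxidative addition of the alkenyl iodide to zerovalent nickel, transmetalation to trivalent chromium and intramolecular addition to the aldehyde close the ten-membered ring with retention of the Z geometry, and polar Felkin–Anh addition anti to the α-silyloxy group should give the (3R) carbinol (2,3-anti).

Step 16
Reactants: 22 silyl ether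
Product: 23 (3aS,5S,6R,8S,9R,10Z,11aR)-8,9-dihydroxy-6,10-dimethyl-3-methylidene-2-oxo-2,3,3a,4,5,6,7,8,9,11a-decahydrocyclodeca[b]furan-5-yl (Z)-2-methylbut-2-enoate
Conditions: HF·pyridine, pyridine, THF, 0 → 23 °C
Reagents that add atoms: none
Why: Fluoride-mediated desilylation under buffered, weakly acidic conditions that leave the angelate, the α-methylene lactone and the allylic diol untouched.

**Compound list**

1 | (S)-5-[(trityloxy)methyl]dihydrofuran-2(3H)-one | O=C1CC[C@@H](COC(c2ccccc2)(c2ccccc2)c2ccccc2)O1 | starting material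
2 | lithium (S)-5-[(trityloxy)methyl]-4,5-dihydrofuran-2-olate (lithium enolate of 1) | [Li+].[O-]C1=CC[C@@H](COC(c2ccccc2)(c2ccccc2)c2ccccc2)O1 | intermediate
3 | (3R,5S)-3-methyl-5-[(trityloxy)methyl]dihydrofuran-2(3H)-one | O=C1[C@H](C)C[C@@H](COC(c2ccccc2)(c2ccccc2)c2ccccc2)O1 | intermediate
4 | (2R,4S)-4-hydroxy-N-methoxy-N,2-dimethyl-5-(trityloxy)pentanamide | CON(C)C(=O)[C@H](C)C[C@H](O)COC(c1ccccc1)(c1ccccc1)c1ccccc1 | intermediate
5 | (2R,4S)-4-(tert-butyldimethylsilyloxy)-N-methoxy-N,2-dimethyl-5-(trityloxy)pentanamide | CON(C)C(=O)[C@H](C)C[C@H](O[Si](C)(C)C(C)(C)C)COC(c1ccccc1)(c1ccccc1)c1ccccc1 | intermediate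
6 | (4R,6S)-6-(tert-butyldimethylsilyloxy)-4-methyl-7-(trityloxy)hept-1-en-3-one | C=CC(=O)[C@H](C)C[C@H](O[Si](C)(C)C(C)(C)C)COC(c1ccccc1)(c1ccccc1)c1ccccc1 | intermediate
7 | acrolein (prop-2-enal) | C=CC=O | starting material
8 | prop-1-yn-1-ylmagnesium bromide | CC#C[Mg]Br | starting material
9 | rac-hex-1-en-4-yn-3-ol | C=CC(O)C#CC | intermediate
10 | (S)-hex-1-en-4-yn-3-ol | C=C[C@H](O)C#CC | intermediate
11 | sodium (S)-2,2-bis(2-methoxyethoxy)-3-methyl-5-vinyl-2,5-dihydro-1,2-oxaaluminol-2-uide (cyclic alkenylalanate) | CC1=C[C@H](C=C)O[Al-]1(OCCOC)OCCOC.[Na+] | intermediate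
12 | (3S,4Z)-5-iodohexa-1,4-dien-3-ol | C=C[C@H](O)/C=C(/C)I | intermediate
13 | (2S,4R,6E,8S,9Z)-2-(tert-butyldimethylsilyloxy)-8-hydroxy-10-iodo-4-methyl-1-(trityloxy)undeca-6,9-dien-5-one | C/C(I)=C/[C@@H](O)/C=C/C(=O)[C@H](C)C[C@H](O[Si](C)(C)C(C)(C)C)COC(c1ccccc1)(c1ccccc1)c1ccccc1 | intermediate
14 | (2Z,4S,5E,8R,10S)-10-(tert-butyldimethylsilyloxy)-2-iodo-8-methyl-7-oxo-11-(trityloxy)undeca-2,5-dien-4-yl prop-2-enoate | C/C(I)=C/[C@@H](OC(=O)C=C)/C=C/C(=O)[C@H](C)C[C@H](O[Si](C)(C)C(C)(C)C)COC(c1ccccc1)(c1ccccc1)c1ccccc1 | intermediate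
15 | (4S,5S)-4-[(3R,5S)-5-(tert-butyldimethylsilyloxy)-3-methyl-2-oxo-6-(trityloxy)hexyl]-5-[(Z)-2-iodoprop-1-en-1-yl]-3-methylidenedihydrofuran-2(3H)-one | C=C1C(=O)O[C@H](/C=C(/C)I)[C@H]1CC(=O)[C@H](C)C[C@H](O[Si](C)(C)C(C)(C)C)COC(c1ccccc1)(c1ccccc1)c1ccccc1 | intermediate
16 | (4S,5S)-4-[(2S,3R,5S)-5-(tert-butyldimethylsilyloxy)-2-hydroxy-3-methyl-6-(trityloxy)hexyl]-5-[(Z)-2-iodoprop-1-en-1-yl]-3-methylidenedihydrofuran-2(3H)-one | C=C1C(=O)O[C@H](/C=C(/C)I)[C@H]1C[C@H](O)[C@H](C)C[C@H](O[Si](C)(C)C(C)(C)C)COC(c1ccccc1)(c1ccccc1)c1ccccc1 | intermediate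
17 | angelic acid, (Z)-2-methylbut-2-enoic acid | C/C=C(/C)C(=O)O | starting material
18 | (Z)-2-methylbut-2-enoic 2,4,6-trichlorobenzoic anhydride | C/C=C(/C)C(=O)OC(=O)c1c(Cl)cc(Cl)cc1Cl | intermediate
19 | (2S,3R,5S)-5-(tert-butyldimethylsilyloxy)-1-[(2S,3S)-2-[(Z)-2-iodoprop-1-en-1-yl]-4-methylidene-5-oxotetrahydrofuran-3-yl]-3-methyl-6-(trityloxy)hexan-2-yl (Z)-2-methylbut-2-enoate | C=C1C(=O)O[C@H](/C=C(/C)I)[C@H]1C[C@H](OC(=O)/C(C)=C\C)[C@H](C)C[C@H](O[Si](C)(C)C(C)(C)C)COC(c1ccccc1)(c1ccccc1)c1ccccc1 | intermediate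
20 | (2S,3R,5S)-5-(tert-butyldimethylsilyloxy)-6-hydroxy-1-[(2S,3S)-2-[(Z)-2-iodoprop-1-en-1-yl]-4-methylidene-5-oxotetrahydrofuran-3-yl]-3-methylhexan-2-yl (Z)-2-methylbut-2-enoate | C=C1C(=O)O[C@H](/C=C(/C)I)[C@H]1C[C@H](OC(=O)/C(C)=C\C)[C@H](C)C[C@H](O[Si](C)(C)C(C)(C)C)CO | intermediate
21 | (2S,3R,5S)-5-(tert-butyldimethylsilyloxy)-1-[(2S,3S)-2-[(Z)-2-iodoprop-1-en-1-yl]-4-methylidene-5-oxotetrahydrofuran-3-yl]-3-methyl-6-oxohexan-2-yl (Z)-2-methylbut-2-enoate | C=C1C(=O)O[C@H](/C=C(/C)I)[C@H]1C[C@H](OC(=O)/C(C)=C\C)[C@H](C)C[C@H](O[Si](C)(C)C(C)(C)C)C=O | intermediate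
22 | (3aS,5S,6R,8S,9R,10Z,11aR)-8-(tert-butyldimethylsilyloxy)-9-hydroxy-6,10-dimethyl-3-methylidene-2-oxo-2,3,3a,4,5,6,7,8,9,11a-decahydrocyclodeca[b]furan-5-yl (Z)-2-methylbut-2-enoate | C=C1C(=O)O[C@@H]2/C=C(/C)[C@@H](O)[C@@H](O[Si](C)(C)C(C)(C)C)C[C@@H](C)[C@@H](OC(=O)/C(C)=C\C)C[C@@H]12 | intermediate
23 | (3aS,5S,6R,8S,9R,10Z,11aR)-8,9-dihydroxy-6,10-dimethyl-3-methylidene-2-oxo-2,3,3a,4,5,6,7,8,9,11a-decahydrocyclodeca[b]furan-5-yl (Z)-2-methylbut-2-enoate | C=C1C(=O)O[C@@H]2/C=C(/C)[C@@H](O)[C@@H](O)C[C@@H](C)[C@@H](OC(=O)/C(C)=C\C)C[C@@H]12 | target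

**Step count and risks**

Total steps: 16. Longest linear sequence: 13 steps (steps 1–4 and 8–16).

Steps most likely to fail:

Step 10. The phosphonium enolate may deprotonate the γ-position (C6) and isomerise the γ-acyloxy enone, or ring closure may be slow because the ester has to adopt its s-cis conformation, so that intermolecular oligomerisation takes over. Fallback, setting out from 13 and returning at 15: 13 is esterified with (diethoxyphosphoryl)acetic acid (DCC, DMAP cat., CH2Cl2) to the phosphonoacetate F1. Treatment with Cs2CO3 in THF at 0 °C brings about stoichiometric intramolecular Michael addition of the stabilised phosphonoacetate anion to C7, giving the α-phosphono lactone F2. Without isolation, F2 undergoes Horner–Wadsworth–Emmons methylenation with paraformaldehyde in the same flask to give 15. The mild carbonate base is chosen so that the alkenyl iodide is not dehydrohalogenated.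

Step 15. Facial selectivity in the ring-closing addition may be poor, because strain in the cyclic transition state can override Felkin–Anh control at C3. Fallback, setting out from 21 and returning at 23: the cyclisation is run as above and the product is carried on whatever its C3 configuration. The (3S)-carbinol F3 is oxidised with Dess–Martin periodinane to the cyclic enone F4 and desilylated with HF·pyridine to the α-hydroxy enone F5. Reduction with Zn(BH4)2 in Et2O at −20 °C under chelation control (zinc bridging the C2 hydroxyl and the C3 carbonyl, hydride delivered anti to the C1 branch) gives the 2,3-anti diol, which is 23. The C3 stereocenter is thus set by reduction and not by C–C bond formation.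

Step 12. Acyl transfer to the hindered C9 carbinol may be slow, and under the basic acylation conditions the angeloyl unit may isomerise from Z to E. Fallback, setting out from 15 and returning at 19: 15 is reduced with (S)-2-methyl-CBS-oxazaborolidine and catecholborane to the (9R)-alcohol F6. Mitsunobu esterification of F6 with angelic acid 17 (PPh3, DIAD, toluene, 0 °C) inverts C9 and gives 19 without any activated angeloyl intermediate.

**Further compounds**

F1 | step 10 | (2Z,4S,5E,8R,10S)-10-(tert-butyldimethylsilyloxy)-2-iodo-8-methyl-7-oxo-11-(trityloxy)undeca-2,5-dien-4-yl 2-(diethoxyphosphoryl)acetate | C/C(I)=C/[C@@H](OC(=O)CP(=O)(OCC)OCC)/C=C/C(=O)[C@H](C)C[C@H](O[Si](C)(C)C(C)(C)C)COC(c1ccccc1)(c1ccccc1)c1ccccc1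
F2 | step 10 | diethyl [(4R,5S)-4-[(3R,5S)-5-(tert-butyldimethylsilyloxy)-3-methyl-2-oxo-6-(trityloxy)hexyl]-5-[(Z)-2-iodoprop-1-en-1-yl]-2-oxotetrahydrofuran-3-yl]phosphonate (both epimers at the phosphorus-bearing carbon) | CCOP(=O)(OCC)C1C(=O)O[C@H](/C=C(/C)I)[C@H]1CC(=O)[C@H](C)C[C@H](O[Si](C)(C)C(C)(C)C)COC(c1ccccc1)(c1ccccc1)c1ccccc1
F3 | step 15 | (3aS,5S,6R,8S,9S,10Z,11aR)-8-(tert-butyldimethylsilyloxy)-9-hydroxy-6,10-dimethyl-3-methylidene-2-oxo-2,3,3a,4,5,6,7,8,9,11a-decahydrocyclodeca[b]furan-5-yl (Z)-2-methylbut-2-enoate (C3 epimer of 22) | C=C1C(=O)O[C@@H]2/C=C(/C)[C@H](O)[C@@H](O[Si](C)(C)C(C)(C)C)C[C@@H](C)[C@@H](OC(=O)/C(C)=C\C)C[C@@H]12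
F4 | step 15 | (3aS,5S,6R,8S,10Z,11aR)-8-(tert-butyldimethylsilyloxy)-6,10-dimethyl-3-methylidene-2,9-dioxo-2,3,3a,4,5,6,7,8,9,11a-decahydrocyclodeca[b]furan-5-yl (Z)-2-methylbut-2-enoate | C=C1C(=O)O[C@@H]2/C=C(/C)C(=O)[C@@H](O[Si](C)(C)C(C)(C)C)C[C@@H](C)[C@@H](OC(=O)/C(C)=C\C)C[C@@H]12
F5 | step 15 | (3aS,5S,6R,8S,10Z,11aR)-8-hydroxy-6,10-dimethyl-3-methylidene-2,9-dioxo-2,3,3a,4,5,6,7,8,9,11a-decahydrocyclodeca[b]furan-5-yl (Z)-2-methylbut-2-enoate | C=C1C(=O)O[C@@H]2/C=C(/C)C(=O)[C@@H](O)C[C@@H](C)[C@@H](OC(=O)/C(C)=C\C)C[C@@H]12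
F6 | step 12 | (4S,5S)-4-[(2R,3R,5S)-5-(tert-butyldimethylsilyloxy)-2-hydroxy-3-methyl-6-(trityloxy)hexyl]-5-[(Z)-2-iodoprop-1-en-1-yl]-3-methylidenedihydrofuran-2(3H)-one | C=C1C(=O)O[C@H](/C=C(/C)I)[C@H]1C[C@@H](O)[C@H](C)C[C@H](O[Si](C)(C)C(C)(C)C)COC(c1ccccc1)(c1ccccc1)c1ccccc1
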